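**Retrosynthetic overview**

1. The strategy rests on the C2 substituent of the 3,6-dihydro-2H-pyran ring (O1, C2–C6, C4=C5). The acrylic acid C(=CH2)CO2H on the (R)-configured C2 is an isopropenyl group whose methyl carbon has been raised to the carboxyl level. It is one of five allylic methyl groups in a molecule with four C=C bonds.
2. Last disconnection: the two C–O bonds of the CO2H group. Three enzymatic oxidations at that one methyl (P450, reductase, O2, NADPH) lead back to the (R)-2-isopropenyl pyran; no ring forms in this step.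
3. The only ring is closed earlier, by ring-closing metathesis across C4=C5 of a bis-allylic ether.
4. The ether (O1–C6 bond) comes from (R)-2-methylhexa-1,5-dien-3-ol, made by Brown allylation of methacrolein, which sets C2, and a 2-(homofarnesyl)allyl bromide.
5. The bromide comes from (2E,6E)-farnesyl bromide and the dianion of 2-methylallyl alcohol.

Key step: step 6

Remark: the C5 chain has two CH2 groups before its first alkene (homofarnesyl). It is therefore built by joining farnesyl bromide to a CH2 carbanion, not by attaching a farnesyl group directly. The P450 of step 6 is assumed to be a variant evolved on compound 12 from a sesquiterpene isopropenyl-methyl oxidase.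

**Route**

Step 1
Reactants: 1 (2E,6E)-farnesyl bromide; 2 2-methylprop-2-en-1-ol
Product: 4 (5E,9E)-6,10,14-trimethyl-2-methylidenepentadeca-5,9,13-trien-1-ol, via dilithiated 2-methylallyl alcohol 3 (not isolated)
Conditions: 2, n-BuLi (2 equiv), TMEDA, Et2O–THF, 0 °C → rt; then 1 (limiting), THF, −78 → 0 °C; H2O
Reagents that add atoms: none
Why: Alkylation of an allylic dianion: the carbon end of the O,C-dilithiated, symmetrical 2-methylallyl unit should displace the primary allylic bromide by SN2 in preference to SN2' at the trisubstituted γ-carbon, which adds the CH2 that makes the chain homofarnesyl and leaves both E alkenes of 1 untouched.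

Step 2
Reactants: 4 (5E,9E)-6,10,14-trimethyl-2-methylidenepentadeca-5,9,13-trien-1-ol
Product: 5 (5E,9E)-2-(bromomethyl)-6,10,14-trimethylpentadeca-1,5,9,13-tetraene
Conditions: CBr4, PPh3, CH2Cl2, 0 °C
Reagents that add atoms: carbon tetrabromide, BrC(Br)(Br)Br
Why: Appel bromination of a primary allylic alcohol under neutral conditions, where an SN2' pathway would return the same 2-substituted allyl bromide and the acid-sensitive trisubstituted alkenes are not exposed to acid.

Step 3
Reactants: 6 methacrolein; 7 allylmagnesium bromide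
Product: 9 (3R)-2-methylhexa-1,5-dien-3-ol, via diisopinocampheylborinate ester 8 (not isolated)
Conditions: 7, (+)-Ipc2BOMe [from (−)-α-pinene], Et2O, 0 °C → rt; then 6, −78 °C; then 3 M NaOH, 30% H2O2, rt
Reagents that add atoms: none
Why: Brown allylboration through a chair Zimmerman–Traxler transition state, in which the (−)-α-pinene-derived Ipc2B-allyl reagent should deliver allyl to the Re face of the aldehyde and so set the carbinol centre as R (O > isopropenyl > allyl CH2 > H), the same facial sense as with aryl and other branched aldehydes.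

Step 4
Reactants: 9 (3R)-2-methylhexa-1,5-dien-3-ol; 5 (5E,9E)-2-(bromomethyl)-6,10,14-trimethylpentadeca-1,5,9,13-tetraene
Product: 11 (3R)-2-methyl-3-{[(5E,9E)-6,10,14-trimethyl-2-methylidenepentadeca-5,9,13-trien-1-yl]oxy}hexa-1,5-diene, via sodium alkoxide 10 (not isolated)
Conditions: 9, NaH, THF, 0 °C; then 5, Bu4NI (cat.), 0 °C → rt
Reagents that add atoms: none
Why: Williamson etherification of a sodium alkoxide with a reactive primary allylic bromide, in which the C–O bond at the stereocentre is not broken so R is kept, and the sodium counter-ion at or below room temperature should keep the anionic oxy-Cope rearrangement of the 1,5-dien-3-olate out of reach.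

Step 5
Reactants: 11 (3R)-2-methyl-3-{[(5E,9E)-6,10,14-trimethyl-2-methylidenepentadeca-5,9,13-trien-1-yl]oxy}hexa-1,5-diene
Product: 12 (2R)-2-(prop-1-en-2-yl)-5-[(3E,7E)-4,8,12-trimethyltrideca-3,7,11-trien-1-yl]-3,6-dihydro-2H-pyran
Conditions: Grubbs II (3 mol%), CH2Cl2 (0.005 M), 40 °C
Reagents that add atoms: none
Why: Ring-closing metathesis in which the carbene loads on the monosubstituted vinyl group and closes onto the 1,1-disubstituted allyl-ether alkene to give the six-membered ring with the C4=C5 trisubstituted alkene and ethylene, whereas the isopropenyl group and the chain alkenes could only give four-membered, tetrasubstituted or medium-ring products and should stay out.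

Step 6
Reactants: 12 (2R)-2-(prop-1-en-2-yl)-5-[(3E,7E)-4,8,12-trimethyltrideca-3,7,11-trien-1-yl]-3,6-dihydro-2H-pyran
Product: 15 2-{(2R)-5-[(3E,7E)-4,8,12-trimethyltrideca-3,7,11-trien-1-yl]-3,6-dihydro-2H-pyran-2-yl}prop-2-enoic acid (CNP0171598.2), via allylic alcohol 13 (not isolated), via enal 14 (not isolated)
Conditions: evolved CYP71AV-type P450 + cytochrome P450 reductase (yeast microsomes), NADP+ (cat.), D-glucose, glucose dehydrogenase, air, KPi pH 7.5, 2-hydroxypropyl-β-cyclodextrin, 30 °C; then pH 3, EtOAc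
Reagents that add atoms: dioxygen, O=O; water, O
Why: Proposed new method: the ferryl porphyrin radical cation (Compound I) abstracts a hydrogen atom from the isopropenyl methyl of 12, and because the resulting 2-substituted allyl radical has two constitutionally identical CH2 ends, hydroxyl rebound at either end gives the same allylic alcohol 13; a second turnover hydroxylates the carbinol C–H to a gem-diol that collapses to enal 14, and a third oxidises the aldehyde (or its hydrate) to acid 15, the oxygen coming from O2 with exchange through water possible at the aldehyde stage. The closest known reaction type is the three-fold P450 oxidation of the isopropenyl methyl of sesquiterpene olefins to 2-substituted acrylic acids by the CYP71AV oxidases of amorphadiene and germacrene A, which has not been shown on an O-heterocycle bearing a C16 polyprenyl chain, so a variant has to be evolved on 12 with 13 and 14 as reporter intermediates. No ring is closed and no stereocentre is formed: C2 (R) is carried through, and its allylic α-oxy hydrogen must stay untouched. The step needs site selectivity for one allylic methyl out of five and chemoselectivity against the C2–H, the ring and chain allylic CH2 groups and four alkenes; only the binding mode can give this, with the compact pyran–isopropenyl head seated over the haem and the lipophilic chain held in the access channel, the shape in which this enzyme family binds its terpene substrates. Doing the oxidation last also means that the base- and nucleophile-sensitive acrylic acid never meets NaH, organolithiums or the ruthenium carbene.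

**Compound list**

1 | (2E,6E)-farnesyl bromide, (2E,6E)-1-bromo-3,7,11-trimethyldodeca-2,6,10-triene | BrC/C=C(\C)CC/C=C(\C)CCC=C(C)C | starting material
2 | 2-methylprop-2-en-1-ol (2-methylallyl alcohol) | C=C(C)CO | starting material
3 | dilithiated 2-methylallyl alcohol, lithium 2-(lithiomethyl)prop-2-en-1-olate | [Li]CC(=C)CO[Li] | intermediate
4 | (5E,9E)-6,10,14-trimethyl-2-methylidenepentadeca-5,9,13-trien-1-ol | C=C(CO)CC/C=C(\C)CC/C=C(\C)CCC=C(C)C | intermediate
5 | (5E,9E)-2-(bromomethyl)-6,10,14-trimethylpentadeca-1,5,9,13-tetraene | C=C(CBr)CC/C=C(\C)CC/C=C(\C)CCC=C(C)C | intermediate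
6 | methacrolein (2-methylprop-2-enal) | C=C(C)C=O | starting material
7 | allylmagnesium bromide | C=CC[Mg]Br | starting material
8 | (3R)-2-methylhexa-1,5-dien-3-yl diisopinocampheylborinate, Ipc groups from (−)-α-pinene | C=C(C)[C@H](OB([C@H]1C[C@H]2C[C@@H]([C@@H]1C)C2(C)C)[C@H]1C[C@H]2C[C@@H]([C@@H]1C)C2(C)C)CC=C | intermediate
9 | (3R)-2-methylhexa-1,5-dien-3-ol | C=C(C)[C@H](O)CC=C | intermediate
10 | sodium (3R)-2-methylhexa-1,5-dien-3-olate | C=C(C)[C@H]([O-])CC=C.[Na+] | intermediate
11 | (3R)-2-methyl-3-{[(5E,9E)-6,10,14-trimethyl-2-methylidenepentadeca-5,9,13-trien-1-yl]oxy}hexa-1,5-diene | C=C(C)[C@H](OCC(=C)CC/C=C(\C)CC/C=C(\C)CCC=C(C)C)CC=C | intermediate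
12 | (2R)-2-(prop-1-en-2-yl)-5-[(3E,7E)-4,8,12-trimethyltrideca-3,7,11-trien-1-yl]-3,6-dihydro-2H-pyran | C=C(C)[C@H]1CC=C(CC/C=C(\C)CC/C=C(\C)CCC=C(C)C)CO1 | intermediate
13 | 2-{(2R)-5-[(3E,7E)-4,8,12-trimethyltrideca-3,7,11-trien-1-yl]-3,6-dihydro-2H-pyran-2-yl}prop-2-en-1-ol | C=C(CO)[C@H]1CC=C(CC/C=C(\C)CC/C=C(\C)CCC=C(C)C)CO1 | intermediate
14 | 2-{(2R)-5-[(3E,7E)-4,8,12-trimethyltrideca-3,7,11-trien-1-yl]-3,6-dihydro-2H-pyran-2-yl}prop-2-enal | C=C(C=O)[C@H]1CC=C(CC/C=C(\C)CC/C=C(\C)CCC=C(C)C)CO1 | intermediate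
15 | 2-{(2R)-5-[(3E,7E)-4,8,12-trimethyltrideca-3,7,11-trien-1-yl]-3,6-dihydro-2H-pyran-2-yl}prop-2-enoic acid (CNP0171598.2) | C=C(C(=O)O)[C@H]1CC=C(CC/C=C(\C)CC/C=C(\C)CCC=C(C)C)CO1 | target

**Step count**

Total steps: 6. Longest linear sequence: 5 (steps 1, 2, 4, 5, 6 from farnesyl bromide).

**Steps most likely to fail**

Step 6 (Proposed new method). The enzyme may not turn over the non-natural substrate, may stall at the alcohol or aldehyde stage, or may hydroxylate or epoxidise elsewhere (chain-terminal methyls, ring alkene, C2–H). The fallback uses known chemistry, sets out from bromide 5 and comes back at allylic alcohol 13; the oxidised carbon is carried in from the start as a protected CH2OH. Commercial 2-methylidenepropane-1,3-diol is mono-protected (NaH, 4-methoxybenzyl chloride, Bu4NI, THF) to 2-{[(4-methoxyphenyl)methoxy]methyl}prop-2-en-1-ol F1 and oxidised (MnO2, CH2Cl2) to 2-{[(4-methoxyphenyl)methoxy]methyl}prop-2-enal F2. Allylboration under the conditions of step 3 should pass through (3R)-2-{[(4-methoxyphenyl)methoxy]methyl}hexa-1,5-dien-3-yl diisopinocampheylborinate F3 and give, after NaOH/H2O2, (3R)-2-{[(4-methoxyphenyl)methoxy]methyl}hexa-1,5-dien-3-ol F4. Its sodium alkoxide, sodium (3R)-2-{[(4-methoxyphenyl)methoxy]methyl}hexa-1,5-dien-3-olate F5 (NaH, THF, 0 °C), is alkylated with 5 to (3R)-2-{[(4-methoxyphenyl)methoxy]methyl}-3-{[(5E,9E)-6,10,14-trimethyl-2-methylidenepentadeca-5,9,13-trien-1-yl]oxy}hexa-1,5-diene F6. Ring-closing metathesis as in step 5 should give (2R)-2-{3-[(4-methoxyphenyl)methoxy]prop-1-en-2-yl}-5-[(3E,7E)-4,8,12-trimethyltrideca-3,7,11-trien-1-yl]-3,6-dihydro-2H-pyran F7. DDQ (CH2Cl2, pH 7 buffer, 0 °C) removes the 4-methoxybenzyl group and delivers 13. From there MnO2 (CH2Cl2) should give enal 14, and Pinnick oxidation (NaClO2, NaH2PO4, 2-methylbut-2-ene, t-BuOH/H2O) should give 15.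

Step 5. The ruthenium carbene may engage the chain alkenes and cause oligomerisation or chain scrambling, closure onto the hindered 1,1-disubstituted alkene may be slow, and Ru–H species may shift double bonds. The fallback closes the ring before the polyene is attached; it sets out from alkoxide 10 and from bromide 1 and comes back at 12. Alkoxide 10 is alkylated with an excess of commercial 3-chloro-2-(chloromethyl)prop-1-ene to (3R)-3-{[2-(chloromethyl)prop-2-en-1-yl]oxy}-2-methylhexa-1,5-diene F8. Its metathesis (Grubbs II, CH2Cl2, 40 °C) has no polyene to contend with and should give (2R)-5-(chloromethyl)-2-(prop-1-en-2-yl)-3,6-dihydro-2H-pyran F9. Separately, 1 and sodium benzenesulfinate (DMF, rt) give (2E,6E)-farnesyl phenyl sulfone F10. Deprotonation (n-BuLi, THF, −78 °C) gives α-lithio farnesyl phenyl sulfone F11, which is alkylated with F9 to (2R)-5-[(3E,7E)-4,8,12-trimethyl-2-(phenylsulfonyl)trideca-3,7,11-trien-1-yl]-2-(prop-1-en-2-yl)-3,6-dihydro-2H-pyran F12 (both epimers at the sulfonyl carbon). Palladium-catalysed hydride desulfonylation (PdCl2(dppp) cat., LiBHEt3, THF, 0 °C) should deliver hydride to the less substituted allyl terminus and give 12 with the E alkene in place.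

Step 1. The allyl anion may attack the γ-carbon of farnesyl bromide (SN2') and give the branched isomer, metalation to the dianion may be incomplete, or a second alkylation or O-alkylation may occur. The fallback builds the 2-substituted allyl alcohol from a methyl ketone; it sets out from 1 and comes back at 4. Bromide 1 alkylates the sodium enolate of ethyl acetoacetate (NaOEt, EtOH) to ethyl (4E,8E)-2-acetyl-5,9,13-trimethyltetradeca-4,8,12-trienoate F13. Saponification (aq. NaOH) and acidification give (4E,8E)-2-acetyl-5,9,13-trimethyltetradeca-4,8,12-trienoic acid F14, which loses CO2 on warming to (5E,9E)-6,10,14-trimethylpentadeca-5,9,13-trien-2-one F15 (farnesylacetone). Kinetic deprotonation at the methyl group (KHMDS, THF, −78 °C) gives potassium (5E,9E)-6,10,14-trimethylpentadeca-1,5,9,13-tetraen-2-olate F16, trapped with PhNTf2 as (5E,9E)-6,10,14-trimethylpentadeca-1,5,9,13-tetraen-2-yl trifluoromethanesulfonate F17. Palladium-catalysed methoxycarbonylation (Pd(OAc)2, PPh3, CO, MeOH, Et3N, DMF) gives methyl (5E,9E)-6,10,14-trimethyl-2-methylidenepentadeca-5,9,13-trienoate F18, and DIBAL-H (CH2Cl2, −78 °C) reduces it to 4.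

**Further compounds**

F1 | step 6 | 2-{[(4-methoxyphenyl)methoxy]methyl}prop-2-en-1-ol | C=C(CO)COCc1ccc(OC)cc1
F2 | step 6 | 2-{[(4-methoxyphenyl)methoxy]methyl}prop-2-enal | C=C(C=O)COCc1ccc(OC)cc1
F3 | step 6 | (3R)-2-{[(4-methoxyphenyl)methoxy]methyl}hexa-1,5-dien-3-yl diisopinocampheylborinate | C=C(COCc1ccc(OC)cc1)[C@H](OB([C@H]1C[C@H]2C[C@@H]([C@@H]1C)C2(C)C)[C@H]1C[C@H]2C[C@@H]([C@@H]1C)C2(C)C)CC=C
F4 | step 6 | (3R)-2-{[(4-methoxyphenyl)methoxy]methyl}hexa-1,5-dien-3-ol | C=C(COCc1ccc(OC)cc1)[C@H](O)CC=C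
F5 | step 6 | sodium (3R)-2-{[(4-methoxyphenyl)methoxy]methyl}hexa-1,5-dien-3-olate | C=C(COCc1ccc(OC)cc1)[C@H]([O-])CC=C.[Na+]
F6 | step 6 | (3R)-2-{[(4-methoxyphenyl)methoxy]methyl}-3-{[(5E,9E)-6,10,14-trimethyl-2-methylidenepentadeca-5,9,13-trien-1-yl]oxy}hexa-1,5-diene | C=C(COCc1ccc(OC)cc1)[C@H](OCC(=C)CC/C=C(\C)CC/C=C(\C)CCC=C(C)C)CC=C
F7 | step 6 | (2R)-2-{3-[(4-methoxyphenyl)methoxy]prop-1-en-2-yl}-5-[(3E,7E)-4,8,12-trimethyltrideca-3,7,11-trien-1-yl]-3,6-dihydro-2H-pyran | C=C(COCc1ccc(OC)cc1)[C@H]1CC=C(CC/C=C(\C)CC/C=C(\C)CCC=C(C)C)CO1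
F8 | step 5 | (3R)-3-{[2-(chloromethyl)prop-2-en-1-yl]oxy}-2-methylhexa-1,5-diene | C=C(C)[C@H](OCC(=C)CCl)CC=C
F9 | step 5 | (2R)-5-(chloromethyl)-2-(prop-1-en-2-yl)-3,6-dihydro-2H-pyran | C=C(C)[C@H]1CC=C(CCl)CO1
F10 | step 5 | (2E,6E)-farnesyl phenyl sulfone, [(2E,6E)-3,7,11-trimethyldodeca-2,6,10-trien-1-yl]sulfonylbenzene | O=S(=O)(C/C=C(\C)CC/C=C(\C)CCC=C(C)C)c1ccccc1
F11 | step 5 | α-lithio (2E,6E)-farnesyl phenyl sulfone | [Li]C(/C=C(\C)CC/C=C(\C)CCC=C(C)C)S(=O)(=O)c1ccccc1
F12 | step 5 | (2R)-5-[(3E,7E)-4,8,12-trimethyl-2-(phenylsulfonyl)trideca-3,7,11-trien-1-yl]-2-(prop-1-en-2-yl)-3,6-dihydro-2H-pyran | C=C(C)[C@H]1CC=C(CC(/C=C(\C)CC/C=C(\C)CCC=C(C)C)S(=O)(=O)c2ccccc2)CO1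
F13 | step 1 | ethyl (4E,8E)-2-acetyl-5,9,13-trimethyltetradeca-4,8,12-trienoate | CCOC(=O)C(C(C)=O)C/C=C(\C)CC/C=C(\C)CCC=C(C)C
F14 | step 1 | (4E,8E)-2-acetyl-5,9,13-trimethyltetradeca-4,8,12-trienoic acid | OC(=O)C(C(C)=O)C/C=C(\C)CC/C=C(\C)CCC=C(C)C
F15 | step 1 | (5E,9E)-6,10,14-trimethylpentadeca-5,9,13-trien-2-one (farnesylacetone) | CC(=O)CC/C=C(\C)CC/C=C(\C)CCC=C(C)C
F16 | step 1 | potassium (5E,9E)-6,10,14-trimethylpentadeca-1,5,9,13-tetraen-2-olate | C=C([O-])CC/C=C(\C)CC/C=C(\C)CCC=C(C)C.[K+]
F17 | step 1 | (5E,9E)-6,10,14-trimethylpentadeca-1,5,9,13-tetraen-2-yl trifluoromethanesulfonate | C=C(OS(=O)(=O)C(F)(F)F)CC/C=C(\C)CC/C=C(\C)CCC=C(C)C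
F18 | step 1 | methyl (5E,9E)-6,10,14-trimethyl-2-methylidenepentadeca-5,9,13-trienoate | C=C(C(=O)OC)CC/C=C(\C)CC/C=C(\C)CCC=C(C)C
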